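## The problem

The target 23 is a chroman-4-one whose benzene ring (ring A) is fully substituted: C4a carries the ketone, C5 a free hydroxyl, C6 the C3 carbon of an octanoic acid, C7 a methoxy group, C8 a prenyl group and C8a the pyranone oxygen O1. It has three stereocentres: C2 (S) and C3 (R) in the pyranone (ring B), which place the two methyl groups cis, and the benzylic carbon of the acid chain (R). The flat arene insulates the benzylic centre from the ring B pair, so two independent, reagent-controlled events are needed; within ring B, C2 can control C3, because C3 arises by protonation of an enol next to an existing C2. The cis-2,3 arrangement is the less stable one and C3 is alpha to the ketone, so base or strong Lewis acid can epimerise it or open ring B by retro-oxa-Michael reaction. The prenyl alkene forbids hydrogenation and strong protic acid once it is present, the 5-hydroxyl lies next to the CH2CO2H arm and could close a dihydrocoumarin, and O5 has to be told apart from O7 and O1. The benzylic centre, by contrast, is beta to the carboxyl group, is not enolisable, and can be set early and carried through. The enabling feature lies at that carbon: it bears a hydrogen, the aryl group and two methylene arms (C2 of the acid chain and C4, which begins the pentyl chain), which is exactly C3 of a 3-arylcyclobutanone with its two ring methylenes. Such a ketone is achiral as long as the aryl group is locally symmetric (O5 and O7 both methyl ethers, O1 para to the chain), and oxygen insertion into one of its two C(=O)–CH2 bonds turns one arm into CH2C(=O)O and the other into CH2O, creating the stereocentre and differentiating the arms at once.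

## Retrosynthesis

**Unmasking, 23 to 22 to 21.** No skeletal bond is cut. The acid is taken back to methyl ester 22 and the 5-hydroxyl to the methyl ether of 21. The ester protects the acid from the organometallic and Lewis-acid steps. Keeping O5 methylated leaves only one free phenol at ring closure, keeps the phenol and ester arm from lactonising, and makes O5 and O7 equivalent in the early intermediates. The forward steps must remove one of two aryl methyl groups (chelation to the C4 carbonyl singles out O5) and cleave the ester without a base strong enough to epimerise C3.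

**C8–prenyl bond, 21 to 19 and 20, then 19 to 18.** The bond between C8 and the prenyl CH2 is cut to aryl iodide 19 and stannane 20, and the iodine is removed to give 18, where C8 is the only aromatic C–H. Electrophilic prenylation at an earlier phenol would give O- and C-alkylation mixtures and invite chroman formation, and a Claisen route needs a free oxygen next to C8, which ring B has consumed. The coupling must be base-free and must join the unsubstituted allyl terminus.

**O1–C2 bond, 18 to 17.** Cutting the ether bond of ring B reveals the ortho-hydroxyaryl tigloyl ketone 17. The neighbouring cuts are C4–C4a (acylation by an aryloxy acid, kept as the reserve) and C2–C3 (a carbenoid insertion, discussed below). The ether cut is preferred because one catalytic step then makes both ring stereocentres from an achiral side chain: C2 by choice of enone face, C3 by protonation. The catalyst must supply all the facial bias, since the benzylic centre is too remote to help or hinder, and the kinetic cis product must not be allowed to equilibrate.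

**C4a–acyl bond, 17 to 15 and 16, then 15 to 14.** The aryl–carbonyl bond is cut to phenol 15 and tigloyl chloride 16. In 15 the two open ring positions are equivalent, each lying between the hydroxyl and a methoxy group, so the acylation cannot give a regioisomer. Phenol 15 comes from benzyl ether 14 by hydrogenolysis, which is safe at this point because no alkene is present.

**C4–C5 bond of the octanoate, 14 to 12 and 13, then 12 to 11 to 9.** The pentyl chain is cut one carbon away from the stereocentre into primary iodide 12 and butylmagnesium bromide 13. The carbon that reacts is not stereogenic and no carbonyl is ever placed on the benzylic carbon. An olefination through an aldehyde at that carbon would be shorter on paper but puts an enolisable group on the stereocentre. Iodide 12 derives from hydroxy ester 11, and 11 from lactone 9, whose carbonyl arm is already the CH2CO2R unit and whose OCH2 arm is the latent electrophile. The opening is planned as saponification and O-alkylation of the carboxylate, because the halosilane or hydrogen-halide reagents that open lactones directly to halo esters would also cleave the aryl benzyl ether.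

**Lactone O–CH2 bond, 9 to 7 (key).** Removing the ring oxygen of 9 and rejoining the CH2 to the carbonyl carbon gives cyclobutanone 7, which has a mirror plane and no stereocentre. The competing routes to a 4-aryl lactone are conjugate addition of an aryl–metal species to a butenolide or reduction of an arylbutenolide. Both must engage a doubly ortho-substituted aryl group in the stereo-determining bond formation; here that group is only a spectator. The forward reaction must choose between two enantiotopic CH2 groups, which only a chiral catalyst can do.

**Cyclobutanone ring, 7 to 6 to 4 and 5, then 4 to 2 and 3, then 2 to 1.** Two ring bonds are cut in a [2+2] sense: 7 comes from dichloro ketone 6, and 6 from styrene 4 and the ketene derived from trichloroacetyl chloride 5. Styrene 4 comes from aldehyde 2 and the one-carbon ylide of phosphonium salt 3, and 2 from commercial phenol 1 by O-benzylation. The polarity of the ketene addition places the aryl group at C3, as required.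

## Roads not taken

**Alternative 1: carbenoid C–H insertion.** This cuts the C2–C3 bond of ring B. Diazo ketone A2, methyl (3R)-3-[3-(2-diazopropanoyl)-4-ethoxy-2,6-dimethoxy-5-(3-methylbut-2-en-1-yl)phenyl]octanoate, would be decomposed by Rh2(S-PTTL)4 or its mirror image. The carbenoid at C3 would insert into a C–H bond of the O-ethyl methylene, closing ring B to give A1, which is the same compound as 21.
- Merits: a C–C bond and both ring stereocentres are formed in one neutral, catalytic event, and cis is the usual kinetic outcome of such insertions next to an ether oxygen. In this respect it is better than the chosen ring closure, which depends on a base catalyst and a kinetic protonation.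
- Weak points: the methyl-bearing carbenoid can undergo 1,2-hydride shift. The 5-methoxy group on the other side of the acyl group offers C–H bonds at the same distance. The prenyl alkene is a carbenoid acceptor. Diazo transfer to a ketone flanked by two ortho substituents is hindered. A2 requires a hexasubstituted arene in which one ethyl ether is distinguished from two methyl ethers.
- Comparison: this road leaves the benzylic centre unsolved, so it could replace only steps 10 and 11. The chosen plan sets against it an arene with no competing insertion sites and precursors that need no diazo chemistry.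

**Alternative 2: ortho-quinone methide annulation.** This cuts the bond between the benzylic carbon and the CH2 of the acid arm together with an O5–acyl bond. Sulfone A4, 5-(benzyloxy)-3-methoxy-2-[1-(4-methylbenzenesulfonyl)hexyl]phenol, would lose sulfinate under Cs2CO3 to give quinone methide A5, 3-(benzyloxy)-6-hexylidene-5-methoxycyclohexa-2,4-dien-1-one. A chiral triazolium-derived carbene would turn an activated acetate ester into a catalyst-bound enolate that adds to the methide carbon and then acylates the phenoxide, giving dihydrocoumarin A3, (4R)-7-(benzyloxy)-5-methoxy-4-pentyl-3,4-dihydro-2H-chromen-2-one.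
- Merits: the stereocentre is made with the whole pentyl chain in place, and the lactone masks the acid and O5 together and distinguishes O5 from O7. No sp3–sp3 coupling and no late demethylation are needed; here it is better than the chosen plan, which spends steps 6 to 8 and 14 on the same ends.
- Weak points: A5 carries hydrogens on the chain next to the methide carbon and can tautomerise to an alkenylphenol or oligomerise. An unsubstituted acetate enolate is the least reactive and least selective of its class. The arene of A3 has two open positions of different reactivity, and the acyl group must enter the less activated one. Once the lactone is opened, two hydroxyls flank the acyl group and the oxa-Michael closure loses its regiocontrol.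
- Comparison: the chosen plan sets against it a mirror-symmetric aryl group, which makes acylation, ring closure and prenylation regiochemically unambiguous, and a stable, easily made ketone as the substrate of the asymmetric step.

**Alternative 3: Danheiser benzannulation.** This takes ring A itself apart (bonds C7–C8, C4a–C8a and C6–C7). Heating cyclobutenone A7, methyl (3R)-3-(2-ethoxy-4-oxocyclobut-2-en-1-yl)octanoate, with siloxyalkyne A8, triisopropyl[(5-methylhex-4-en-1-yn-1-yl)oxy]silane, would give phenol A6, methyl (3R)-3-[6-ethoxy-2-hydroxy-3-(3-methylbut-2-en-1-yl)-4-(triisopropylsilyloxy)phenyl]octanoate. The sequence is ring opening, [2+2] addition, a second ring opening and six-electron electrocyclisation.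
- Merits: it is convergent, the prenyl group is in place from the start, and the three oxygens emerge differentiated (free hydroxyl, silyl ether, ethyl ether). Steps 12 and 13 of the chosen route would not be needed, which is a real advantage in step economy at the arene.
- Weak points: the key step creates no stereocentre. The benzylic centre must already be present in A7, and no reliable asymmetric way to attach that chain to the sp3 carbon of a 3-alkoxycyclobutenone is at hand. A8 needs a multi-step preparation. After the annulation the methylation, desilylation, acylation, ring closure, de-ethylation and hydrolysis still remain.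
- Comparison: the chosen plan sets against it a catalytic answer to the benzylic centre on a four-step achiral precursor, at the price of a late iodination and cross-coupling.

Key step: step 5

Assumption: the senses of induction are taken from simpler members of each substrate class (the (R)-phosphoric acid for the (4R)-lactone in step 5; quinidine for the 2S series in step 11, quinine being taken to give 2R), and the antipodal acid or quinine would be substituted, with no other change, if the first samples show the opposite sense.

## Route

Step 1
Reactants: 1 4-hydroxy-2,6-dimethoxybenzaldehyde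
Product: 2 4-(benzyloxy)-2,6-dimethoxybenzaldehyde
Conditions: BnBr, K2CO3, DMF, 60 °C
Reagents that add atoms: benzyl bromide, BrCc1ccccc1
Why: Williamson ether synthesis; the phenol is para to the aldehyde and is fully deprotonated by carbonate. The benzyl ether withstands every step up to 14 and is removed by hydrogenolysis before any alkene is present.

Step 2
Reactants: 2 4-(benzyloxy)-2,6-dimethoxybenzaldehyde; 3 methyltriphenylphosphonium bromide
Product: 4 5-(benzyloxy)-2-ethenyl-1,3-dimethoxybenzene
Conditions: 3, KOtBu, THF, 0 °C to rt
Reagents that add atoms: methyltriphenylphosphonium bromide (3), C[P+](c1ccccc1)(c1ccccc1)c1ccccc1.[Br-]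
Why: Wittig methylenation; the unstabilised ylide adds even to an electron-rich, doubly ortho-substituted aldehyde, and the substrate has no enolisable position.

Step 3
Reactants: 4 5-(benzyloxy)-2-ethenyl-1,3-dimethoxybenzene; 5 trichloroacetyl chloride
Product: 6 rac-3-[4-(benzyloxy)-2,6-dimethoxyphenyl]-2,2-dichlorocyclobutan-1-one
Conditions: 5 (slow addition), Zn–Cu couple, POCl3, Et2O, rt
Reagents that add atoms: trichloroacetyl chloride (5), ClC(Cl)(Cl)C(Cl)=O
Why: [2+2] cycloaddition of dichloroketene, generated by zinc dechlorination of 5, with the styrene. The ketene carbonyl carbon bonds to the terminal CH2 and the CCl2 carbon to the benzylic carbon through a polarised transition state stabilised by the trioxygenated ring, so only the 3-aryl isomer is expected. POCl3 ties up ZnCl2 and so protects the styrene from cationic polymerisation.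

Step 4
Reactants: 6 rac-3-[4-(benzyloxy)-2,6-dimethoxyphenyl]-2,2-dichlorocyclobutan-1-one
Product: 7 3-[4-(benzyloxy)-2,6-dimethoxyphenyl]cyclobutan-1-one
Conditions: Zn dust, AcOH, rt
Reagents that add atoms: none
Why: Reductive dechlorination of an alpha,alpha-dichloro ketone by zinc in acetic acid through the zinc enolate; the ring, the benzyl ether and the arene are untouched, and the product has a mirror plane through C1 and C3.

Step 5
Reactants: 7 3-[4-(benzyloxy)-2,6-dimethoxyphenyl]cyclobutan-1-one
Product: 9 (4R)-4-[4-(benzyloxy)-2,6-dimethoxyphenyl]oxolan-2-one, via Criegee adduct 8 (not isolated)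
Conditions: 30% aq. H2O2 (1.5 equiv), (R)-3,3'-di(pyren-1-yl)-5,5',6,6',7,7',8,8'-octahydro-1,1'-binaphthalene-2,2'-diyl hydrogen phosphate (10 mol%), CHCl3, −40 °C
Reagents that add atoms: hydrogen peroxide, OO
Why: Hydrogen peroxide, held and activated by the bifunctional phosphoric acid (acidic OH to the carbonyl oxygen, phosphoryl oxygen to the peroxide hydrogen), adds to the strained carbonyl of 7 to give Criegee adduct 8, and in the stereo-determining step one ring CH2 migrates from carbon to the proximal peroxide oxygen, antiperiplanar to the breaking O–O bond, as water leaves. The gamma-lactone ring is therefore closed not by a cyclisation but by ring expansion, a 1,2-shift of carbon to oxygen that inserts oxygen into the four-membered ring and is driven by release of cyclobutanone strain, which is why a weak oxidant suffices at low temperature. The closest known reaction type is the chiral-Brønsted-acid-catalysed Baeyer–Villiger desymmetrisation of 3-arylcyclobutanones with aqueous hydrogen peroxide, and the only untested element is the doubly ortho-substituted aryl group. The single new stereocentre, C4 of the lactone (the former C3 of the ketone, which changes none of its bonds), is set by the catalyst alone: the chiral phosphate bound to 8 decides which of the two enantiotopic methylene groups reaches the migrating geometry. The selectivity needed is thus enantiotopic group selection, with no question of regiochemistry or migratory aptitude, because the mirror plane of 7 makes the two candidates identical primary alkyl groups. The substrate helps in that the large aryl group fixes the puckered ring with the aryl pseudo-equatorial, so the catalyst reads a rigid scaffold, and in that the aryl group is remote from the carbonyl carbon and cannot migrate, while the electron-rich ring and the benzyl ether are inert to dilute peroxide under a weak acid. Lactone 9 is to be crystallised to raise its enantiomeric purity before it is carried on.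

Step 6
Reactants: 9 (4R)-4-[4-(benzyloxy)-2,6-dimethoxyphenyl]oxolan-2-one
Product: 11 methyl (3R)-3-[4-(benzyloxy)-2,6-dimethoxyphenyl]-4-hydroxybutanoate, via sodium hydroxy carboxylate 10 (not isolated)
Conditions: NaOH (1.05 equiv), THF–MeOH–H2O, rt; evaporate; MeI, DMF, 0 °C to rt
Reagents that add atoms: sodium hydroxide, [Na+].[OH-]; iodomethane, CI
Why: Saponification by acyl–oxygen cleavage followed by SN2 O-methylation of the carboxylate; the free hydroxy acid, which would relactonise, is never formed, and the basic then neutral conditions leave the three aryl ethers alone. The stereocentre changes no bond; 11 is used without delay.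

Step 7
Reactants: 11 methyl (3R)-3-[4-(benzyloxy)-2,6-dimethoxyphenyl]-4-hydroxybutanoate
Product: 12 methyl (3R)-3-[4-(benzyloxy)-2,6-dimethoxyphenyl]-4-iodobutanoate
Conditions: I2, PPh3, imidazole, CH2Cl2, 0 °C
Reagents that add atoms: iodine, II
Why: Appel-type iodination; iodide displaces the alkoxyphosphonium group at the primary carbon (SN2), and the adjacent stereocentre is not involved. The iodide is kept cold and used at once, since gamma-iodo esters revert to the lactone on heating.

Step 8
Reactants: 12 methyl (3R)-3-[4-(benzyloxy)-2,6-dimethoxyphenyl]-4-iodobutanoate; 13 butylmagnesium bromide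
Product: 14 methyl (3R)-3-[4-(benzyloxy)-2,6-dimethoxyphenyl]octanoate
Conditions: 13 (1.5 equiv, slow addition), Li2CuCl4 (3 mol%), NMP (4 equiv), THF, 0 °C
Reagents that add atoms: butylmagnesium bromide (13), CCCC[Mg]Br
Why: Copper-catalysed sp3–sp3 cross-coupling of a primary alkyl iodide with a Grignard reagent; the catalytic cuprate reacts with the iodide faster than the Grignard reagent adds to the ester, helped by NMP and slow addition. The carbon that is substituted is not stereogenic and no enolisable group is formed at the benzylic centre.

Step 9
Reactants: 14 methyl (3R)-3-[4-(benzyloxy)-2,6-dimethoxyphenyl]octanoate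
Product: 15 methyl (3R)-3-(4-hydroxy-2,6-dimethoxyphenyl)octanoate
Conditions: H2 (1 atm), 10% Pd/C, EtOAc–MeOH, rt
Reagents that add atoms: none
Why: Hydrogenolysis of an aryl benzyl ether; nothing else in 14 is reducible under these conditions.

Step 10
Reactants: 15 methyl (3R)-3-(4-hydroxy-2,6-dimethoxyphenyl)octanoate; 16 tigloyl chloride ((2E)-2-methylbut-2-enoyl chloride)
Product: 17 methyl (3R)-3-{4-hydroxy-2,6-dimethoxy-3-[(2E)-2-methylbut-2-enoyl]phenyl}octanoate
Conditions: 16 (1.2 equiv), TiCl4 (2.2 equiv), CH2Cl2, −40 to 0 °C
Reagents that add atoms: tigloyl chloride (16), C/C=C(\C)C(Cl)=O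
Why: Friedel–Crafts C-acylation ortho to the phenol through the titanium phenoxide; the two open positions are equivalent, so only one regioisomer can form. The product is held as a six-membered titanium chelate, which discourages a second acylation and premature ring closure, and TiCl4 does not cleave the methyl ethers.

Step 11
Reactants: 17 methyl (3R)-3-{4-hydroxy-2,6-dimethoxy-3-[(2E)-2-methylbut-2-enoyl]phenyl}octanoate
Product: 18 methyl (3R)-3-[(2S,3R)-5,7-dimethoxy-2,3-dimethyl-4-oxo-3,4-dihydro-2H-chromen-6-yl]octanoate
Conditions: quinidine (20 mol%), PhCl, 15 °C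
Reagents that add atoms: none
Why: Cinchona-base-catalysed intramolecular oxa-Michael addition (6-endo-trig) of the only free phenol to the tigloyl enone; the quinuclidine nitrogen activates the phenol while the alkaloid hydroxyl hydrogen-bonds to the carbonyl, which fixes the enone face and sets C2 as S. Kinetic protonation of the resulting enol at C3 on the face away from the new C2 methyl group gives the cis (3R) isomer; the reaction is stopped at full conversion so that the product is not left to epimerise to trans.

Step 12
Reactants: 18 methyl (3R)-3-[(2S,3R)-5,7-dimethoxy-2,3-dimethyl-4-oxo-3,4-dihydro-2H-chromen-6-yl]octanoate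
Product: 19 methyl (3R)-3-[(2S,3R)-8-iodo-5,7-dimethoxy-2,3-dimethyl-4-oxo-3,4-dihydro-2H-chromen-6-yl]octanoate
Conditions: NIS (1.05 equiv), MeCN, 0 °C to rt, dark
Reagents that add atoms: N-iodosuccinimide, O=C1CCC(=O)N1I
Why: Electrophilic aromatic iodination at C8, the only aromatic C–H, which is activated by oxygen substituents at both ortho positions and at the para position; the neutral reagent avoids acid- or base-mediated epimerisation at C3.

Step 13
Reactants: 19 methyl (3R)-3-[(2S,3R)-8-iodo-5,7-dimethoxy-2,3-dimethyl-4-oxo-3,4-dihydro-2H-chromen-6-yl]octanoate; 20 tributyl(3-methylbut-2-en-1-yl)stannane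
Product: 21 methyl (3R)-3-[(2S,3R)-5,7-dimethoxy-2,3-dimethyl-8-(3-methylbut-2-en-1-yl)-4-oxo-3,4-dihydro-2H-chromen-6-yl]octanoate
Conditions: 20 (1.5 equiv), Pd(PPh3)4 (10 mol%), DMF, 90 °C
Reagents that add atoms: tributyl(3-methylbut-2-en-1-yl)stannane (20), CC(C)=CC[Sn](CCCC)(CCCC)CCCC
Why: Stille cross-coupling, chosen because it is base-free and tolerates the ketone and the ester; the aryl iodide adds oxidatively to zerovalent palladium, the allyl group is transferred from tin, and reductive elimination at the unsubstituted allyl terminus of the equilibrating allylpalladium species gives the linear prenyl arene.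

Step 14
Reactants: 21 methyl (3R)-3-[(2S,3R)-5,7-dimethoxy-2,3-dimethyl-8-(3-methylbut-2-en-1-yl)-4-oxo-3,4-dihydro-2H-chromen-6-yl]octanoate
Product: 22 methyl (3R)-3-[(2S,3R)-5-hydroxy-7-methoxy-2,3-dimethyl-8-(3-methylbut-2-en-1-yl)-4-oxo-3,4-dihydro-2H-chromen-6-yl]octanoate
Conditions: BCl3 (1.5 equiv), CH2Cl2, −78 to −20 °C; MeOH, then aq. NaHCO3
Reagents that add atoms: none
Why: Chelation-controlled O-demethylation; BCl3 binds the C4 carbonyl and the peri 5-methoxy oxygen in a six-membered chelate and chloride removes that methyl group only, the 7-methoxy group having no such assistance. The low temperature and the cold quench spare the prenyl alkene and the cis ring stereochemistry.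

Step 15
Reactants: 22 methyl (3R)-3-[(2S,3R)-5-hydroxy-7-methoxy-2,3-dimethyl-8-(3-methylbut-2-en-1-yl)-4-oxo-3,4-dihydro-2H-chromen-6-yl]octanoate
Product: 23 (3R)-3-[(2S,3R)-5-hydroxy-7-methoxy-2,3-dimethyl-8-(3-methylbut-2-en-1-yl)-4-oxo-3,4-dihydro-2H-chromen-6-yl]octanoic acid
Conditions: Me3SnOH (5 equiv), ClCH2CH2Cl, 70 °C; then 1 M HCl wash
Reagents that add atoms: trimethyltin hydroxide, C[Sn](C)(C)O
Why: Ester cleavage by trimethyltin hydroxide, a near-neutral hydroxide transfer to the ester carbonyl, chosen because alkali hydroxides would epimerise C3 or open ring B by retro-oxa-Michael reaction; the acid wash releases the carboxylic acid and the phenol from tin.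

## Compound list

1 | 4-hydroxy-2,6-dimethoxybenzaldehyde | O=Cc1c(OC)cc(O)cc1OC | starting material
2 | 4-(benzyloxy)-2,6-dimethoxybenzaldehyde | O=Cc1c(OC)cc(OCc2ccccc2)cc1OC | intermediate
3 | methyltriphenylphosphonium bromide | C[P+](c1ccccc1)(c1ccccc1)c1ccccc1.[Br-] | starting material
4 | 5-(benzyloxy)-2-ethenyl-1,3-dimethoxybenzene | C=Cc1c(OC)cc(OCc2ccccc2)cc1OC | intermediate
5 | trichloroacetyl chloride | ClC(Cl)(Cl)C(Cl)=O | starting material
6 | rac-3-[4-(benzyloxy)-2,6-dimethoxyphenyl]-2,2-dichlorocyclobutan-1-one | O=C1CC(c2c(OC)cc(OCc3ccccc3)cc2OC)C1(Cl)Cl | intermediate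
7 | 3-[4-(benzyloxy)-2,6-dimethoxyphenyl]cyclobutan-1-one | O=C1CC(C1)c1c(OC)cc(OCc2ccccc2)cc1OC | intermediate
8 | 3-[4-(benzyloxy)-2,6-dimethoxyphenyl]-1-hydroperoxycyclobutan-1-ol (Criegee adduct, not isolated) | OOC1(O)CC(C1)c1c(OC)cc(OCc2ccccc2)cc1OC | intermediate
9 | (4R)-4-[4-(benzyloxy)-2,6-dimethoxyphenyl]oxolan-2-one | O1C[C@H](CC1=O)c2c(OC)cc(OCc3ccccc3)cc2OC | intermediate
10 | sodium (3R)-3-[4-(benzyloxy)-2,6-dimethoxyphenyl]-4-hydroxybutanoate (not isolated) | OC[C@H](CC(=O)[O-])c1c(OC)cc(OCc2ccccc2)cc1OC.[Na+] | intermediate
11 | methyl (3R)-3-[4-(benzyloxy)-2,6-dimethoxyphenyl]-4-hydroxybutanoate | OC[C@H](CC(=O)OC)c1c(OC)cc(OCc2ccccc2)cc1OC | intermediate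
12 | methyl (3R)-3-[4-(benzyloxy)-2,6-dimethoxyphenyl]-4-iodobutanoate | IC[C@H](CC(=O)OC)c1c(OC)cc(OCc2ccccc2)cc1OC | intermediate
13 | butylmagnesium bromide | CCCC[Mg]Br | starting material
14 | methyl (3R)-3-[4-(benzyloxy)-2,6-dimethoxyphenyl]octanoate | CCCCC[C@H](CC(=O)OC)c1c(OC)cc(OCc2ccccc2)cc1OC | intermediate
15 | methyl (3R)-3-(4-hydroxy-2,6-dimethoxyphenyl)octanoate | CCCCC[C@H](CC(=O)OC)c1c(OC)cc(O)cc1OC | intermediate
16 | tigloyl chloride, (2E)-2-methylbut-2-enoyl chloride | C/C=C(\C)C(Cl)=O | starting material
17 | methyl (3R)-3-{4-hydroxy-2,6-dimethoxy-3-[(2E)-2-methylbut-2-enoyl]phenyl}octanoate | CCCCC[C@H](CC(=O)OC)c1c(OC)cc(O)c(C(=O)/C(C)=C/C)c1OC | intermediate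
18 | methyl (3R)-3-[(2S,3R)-5,7-dimethoxy-2,3-dimethyl-4-oxo-3,4-dihydro-2H-chromen-6-yl]octanoate | CCCCC[C@H](CC(=O)OC)c1c(OC)c2c(cc1OC)O[C@@H](C)[C@@H](C)C2=O | intermediate
19 | methyl (3R)-3-[(2S,3R)-8-iodo-5,7-dimethoxy-2,3-dimethyl-4-oxo-3,4-dihydro-2H-chromen-6-yl]octanoate | CCCCC[C@H](CC(=O)OC)c1c(OC)c2c(c(I)c1OC)O[C@@H](C)[C@@H](C)C2=O | intermediate
20 | tributyl(3-methylbut-2-en-1-yl)stannane | CC(C)=CC[Sn](CCCC)(CCCC)CCCC | starting material
21 | methyl (3R)-3-[(2S,3R)-5,7-dimethoxy-2,3-dimethyl-8-(3-methylbut-2-en-1-yl)-4-oxo-3,4-dihydro-2H-chromen-6-yl]octanoate | CCCCC[C@H](CC(=O)OC)c1c(OC)c2c(c(CC=C(C)C)c1OC)O[C@@H](C)[C@@H](C)C2=O | intermediate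
22 | methyl (3R)-3-[(2S,3R)-5-hydroxy-7-methoxy-2,3-dimethyl-8-(3-methylbut-2-en-1-yl)-4-oxo-3,4-dihydro-2H-chromen-6-yl]octanoate | CCCCC[C@H](CC(=O)OC)c1c(O)c2c(c(CC=C(C)C)c1OC)O[C@@H](C)[C@@H](C)C2=O | intermediate
23 | (3R)-3-[(2S,3R)-5-hydroxy-7-methoxy-2,3-dimethyl-8-(3-methylbut-2-en-1-yl)-4-oxo-3,4-dihydro-2H-chromen-6-yl]octanoic acid | CCCCC[C@H](CC(=O)O)c1c(O)c2c(c(CC=C(C)C)c1OC)O[C@@H](C)[C@@H](C)C2=O | target

## Step count and least certain steps

Total step count: 15. Longest linear sequence: 15 steps from 1; the route is linear, and 3, 5, 13, 16 and 20 are used as purchased.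

**Step 5 (key step).** The most likely failure is incomplete discrimination between the two enantiotopic methylene groups: the two ortho-methoxy groups turn the aryl ring out of the ring plane and change how the Criegee adduct sits against the chiral phosphate. A lesser concern is acid-promoted heterolysis of the strained ring assisted by the electron-rich aryl group.
Fallback, from 7 back to 9: oxidation of 7 with 3-chloroperbenzoic acid and NaHCO3 in CH2Cl2 gives racemic 4-[4-(benzyloxy)-2,6-dimethoxyphenyl]oxolan-2-one F1. Heating F1 with (1R)-1-phenylethan-1-amine (2-hydroxypyridine catalysis, toluene) opens it to two diastereomeric hydroxy amides: (3R)-3-[4-(benzyloxy)-2,6-dimethoxyphenyl]-4-hydroxy-N-[(1R)-1-phenylethyl]butanamide F2 and (3S)-3-[4-(benzyloxy)-2,6-dimethoxyphenyl]-4-hydroxy-N-[(1R)-1-phenylethyl]butanamide F3. These are separated by crystallisation or chromatography, and F2 is relactonised with dilute sulfuric acid in dioxane, which returns the amine and rejoins the route at 9. The same amide cycle can be applied to enantioenriched 9 if only an upgrade is needed.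

**Step 3.** The trioxygenated styrene may polymerise cationically under the zinc salts, and the acid chloride may acylate the activated ring positions in competition with ketene formation.
Fallback, from 4 back to 7: the keteniminium triflate generated from N,N-dimethylacetamide, triflic anhydride and 2,4,6-collidine in 1,2-dichloroethane adds to the styrene in a [2+2] sense to give N-{3-[4-(benzyloxy)-2,6-dimethoxyphenyl]cyclobutylidene}-N-methylmethanaminium trifluoromethanesulfonate F4. Hydrolysis with aqueous NaHCO3 rejoins the route at 7, bypassing 6 and step 4, with no zinc salt and no acid chloride present.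

**Step 8 (with step 7).** Three processes can compete with the coupling: addition of the Grignard reagent to the ester, enolisation of the ester followed by intramolecular displacement of iodide (three-membered ring closure), and, whenever the primary carbon is activated, migration of the very electron-rich aryl group through a bridged phenonium ion.
Fallback, from 11 back to 15: buffered Dess–Martin oxidation of 11 gives methyl (3R)-3-[4-(benzyloxy)-2,6-dimethoxyphenyl]-4-oxobutanoate F5. Salt-free Wittig reaction with the ylide from butyltriphenylphosphonium bromide and NaHMDS at −78 °C gives methyl (3S,4Z)-3-[4-(benzyloxy)-2,6-dimethoxyphenyl]oct-4-enoate F6; the spatial arrangement is unchanged, and the descriptor changes only because the aryl group outranks the alkene arm. Hydrogenation over Pd/C saturates the alkene and removes the benzyl group in one operation, rejoining the route at 15 and bypassing 12 and 14. The price is an enolisable aldehyde at the stereocentre, which is why this is the reserve.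

**Step 11.** Facial selectivity may be poor with the pseudo-enantiomeric alkaloid on an enone twisted by its ortho-methoxy neighbour, and the cis relationship may erode by epimerisation at C3 during a slow reaction.
Fallback, from 15 back to 18 (step 10 is bypassed as well): Fráter–Seebach methylation (LDA, iodomethane) of commercial tert-butyl (3R)-3-hydroxybutanoate gives tert-butyl (2R,3R)-3-hydroxy-2-methylbutanoate F7. Mitsunobu etherification of 15 with F7 (PPh3, diisopropyl azodicarboxylate, toluene) inverts the carbinol carbon and gives methyl (3R)-3-(4-{[(2S,3R)-4-tert-butoxy-3-methyl-4-oxobutan-2-yl]oxy}-2,6-dimethoxyphenyl)octanoate F8. Trifluoroacetic acid removes the tert-butyl group to give (2R,3S)-3-{3,5-dimethoxy-4-[(3R)-1-methoxy-1-oxooctan-3-yl]phenoxy}-2-methylbutanoic acid F9, which is not isolated. Trifluoroacetic anhydride then cyclises it by intramolecular Friedel–Crafts acylation at either of the two equivalent ortho positions, rejoining the route at 18. Both ring stereocentres then come from the chiral pool and an SN2 inversion instead of from catalyst control.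

**Step 13.** Coupling may occur through the substituted allyl terminus, and oxidative addition at the doubly ortho-substituted, electron-rich iodide may be slow enough for reductive loss of iodine to compete.
Fallback, from 19 back to 21: Stille coupling of 19 with allyltributylstannane (Pd(PPh3)4, DMF), in which the two allyl termini are identical, gives methyl (3R)-3-[(2S,3R)-5,7-dimethoxy-2,3-dimethyl-4-oxo-8-(prop-2-en-1-yl)-3,4-dihydro-2H-chromen-6-yl]octanoate F10. Olefin cross-metathesis with excess 2-methylbut-2-ene and the second-generation Grubbs catalyst (H2IMes)(PCy3)Cl2Ru=CHPh converts the allyl into the prenyl group and rejoins the route at 21.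

## Further compounds

F1 | step 5 | rac-4-[4-(benzyloxy)-2,6-dimethoxyphenyl]oxolan-2-one | O=C1CC(CO1)c1c(OC)cc(OCc2ccccc2)cc1OC
F2 | step 5 | (3R)-3-[4-(benzyloxy)-2,6-dimethoxyphenyl]-4-hydroxy-N-[(1R)-1-phenylethyl]butanamide | OC[C@H](CC(=O)N[C@H](C)c1ccccc1)c1c(OC)cc(OCc2ccccc2)cc1OC
F3 | step 5 | (3S)-3-[4-(benzyloxy)-2,6-dimethoxyphenyl]-4-hydroxy-N-[(1R)-1-phenylethyl]butanamide | OC[C@@H](CC(=O)N[C@H](C)c1ccccc1)c1c(OC)cc(OCc2ccccc2)cc1OC
F4 | step 3 | N-{3-[4-(benzyloxy)-2,6-dimethoxyphenyl]cyclobutylidene}-N-methylmethanaminium trifluoromethanesulfonate | C[N+](C)=C1CC(C1)c1c(OC)cc(OCc2ccccc2)cc1OC.[O-]S(=O)(=O)C(F)(F)F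
F5 | step 8 | methyl (3R)-3-[4-(benzyloxy)-2,6-dimethoxyphenyl]-4-oxobutanoate | O=C[C@H](CC(=O)OC)c1c(OC)cc(OCc2ccccc2)cc1OC
F6 | step 8 | methyl (3S,4Z)-3-[4-(benzyloxy)-2,6-dimethoxyphenyl]oct-4-enoate | CCC/C=C\[C@H](CC(=O)OC)c1c(OC)cc(OCc2ccccc2)cc1OC
F7 | step 11 | tert-butyl (2R,3R)-3-hydroxy-2-methylbutanoate | O[C@H](C)[C@@H](C)C(=O)OC(C)(C)C
F8 | step 11 | methyl (3R)-3-(4-{[(2S,3R)-4-tert-butoxy-3-methyl-4-oxobutan-2-yl]oxy}-2,6-dimethoxyphenyl)octanoate | CCCCC[C@H](CC(=O)OC)c1c(OC)cc(O[C@@H](C)[C@@H](C)C(=O)OC(C)(C)C)cc1OC
F9 | step 11 | (2R,3S)-3-{3,5-dimethoxy-4-[(3R)-1-methoxy-1-oxooctan-3-yl]phenoxy}-2-methylbutanoic acid | CCCCC[C@H](CC(=O)OC)c1c(OC)cc(O[C@@H](C)[C@@H](C)C(=O)O)cc1OC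
F10 | step 13 | methyl (3R)-3-[(2S,3R)-5,7-dimethoxy-2,3-dimethyl-4-oxo-8-(prop-2-en-1-yl)-3,4-dihydro-2H-chromen-6-yl]octanoate | CCCCC[C@H](CC(=O)OC)c1c(OC)c2c(c(CC=C)c1OC)O[C@@H](C)[C@@H](C)C2=O
A1 | alternative 1 | methyl (3R)-3-[(2S,3R)-5,7-dimethoxy-2,3-dimethyl-8-(3-methylbut-2-en-1-yl)-4-oxo-3,4-dihydro-2H-chromen-6-yl]octanoate (identical with 21) | CCCCC[C@H](CC(=O)OC)c1c(OC)c2c(c(CC=C(C)C)c1OC)O[C@@H](C)[C@@H](C)C2=O
A2 | alternative 1 | methyl (3R)-3-[3-(2-diazopropanoyl)-4-ethoxy-2,6-dimethoxy-5-(3-methylbut-2-en-1-yl)phenyl]octanoate | CCCCC[C@H](CC(=O)OC)c1c(OC)c(C(=O)C(C)=[N+]=[N-])c(OCC)c(CC=C(C)C)c1OC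
A3 | alternative 2 | (4R)-7-(benzyloxy)-5-methoxy-4-pentyl-3,4-dihydro-2H-chromen-2-one | CCCCC[C@@H]1CC(=O)Oc2cc(OCc3ccccc3)cc(OC)c21
A4 | alternative 2 | 5-(benzyloxy)-3-methoxy-2-[1-(4-methylbenzenesulfonyl)hexyl]phenol | CCCCCC(c1c(O)cc(OCc2ccccc2)cc1OC)S(=O)(=O)c1ccc(C)cc1
A5 | alternative 2 | 3-(benzyloxy)-6-hexylidene-5-methoxycyclohexa-2,4-dien-1-one | CCCCCC=C1C(=O)C=C(OCc2ccccc2)C=C1OC
A6 | alternative 3 | methyl (3R)-3-[6-ethoxy-2-hydroxy-3-(3-methylbut-2-en-1-yl)-4-(triisopropylsilyloxy)phenyl]octanoate | CCCCC[C@H](CC(=O)OC)c1c(O)c(CC=C(C)C)c(O[Si](C(C)C)(C(C)C)C(C)C)cc1OCC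
A7 | alternative 3 | methyl (3R)-3-(2-ethoxy-4-oxocyclobut-2-en-1-yl)octanoate | CCCCC[C@H](CC(=O)OC)C1C(=O)C=C1OCC
A8 | alternative 3 | triisopropyl[(5-methylhex-4-en-1-yn-1-yl)oxy]silane | CC(C)=CCC#CO[Si](C(C)C)(C(C)C)C(C)C
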